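## The problem

The target is a nonaphenol built around a central benzene ring (ring C, carbons C1 to C6) that has hydrogen only at C2. C1–O and C6 belong to a 2,3-trans-dihydrofuran (ring D1: O, C-a, C-b). C6 and C5 belong to a seven-membered carbocycle (ring S: C6, C-b, two adjacent carbons of the resorcinol ring B, C-c, a CH2 group, C5). C3–O and C4 belong to a second 2,3-trans-dihydrofuran (ring D2: O, C-e, C-d). There are five stereocentres, written (aR,bR,cR,dS,eS) below: C-a (ring A, 4-hydroxyphenyl), C-b, C-c (ring E, 2,4-dihydroxyphenyl), C-d (ring F, 3,5-dihydroxyphenyl) and C-e (ring G, 2,4-dihydroxyphenyl).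

C-a and C-e are benzylic ether carbons with donor aryl groups. They can ionise and reclose, so each follows its neighbour into the trans ring. C-b and C-d cannot be corrected later, and the two dihydrofurans have opposite absolute sense and lie far apart, so each must be set by a reagent.

C-c is the hidden difficulty. The tricycle B–S–C is folded about the axis through C-b and the C-c/CH2 bond. The fused ring D1 forces H-b onto the convex face, and the target has ring E on that same face. The hydrogen on C-c therefore lies inside the fold and cannot be delivered by a reagent approaching from outside.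

The nine phenols are oxidation-prone and are carried as methyl ethers to the last step, so the two oxygens of ring C must be distinguishable from nine others. The dihydrofuran C–O bonds are acid-labile, and H-b is base-labile because removing it would expel the ring D1 aryloxide.

The feature that opens the key step is in ring S. The CH2 on C5 of ring C and C-c on ring B are adjacent sp3 carbons, each flanked by an arene, so the bond between them is a reduced stilbene bond. It can be made by joining a ring C aldehyde to a ring B diaryl ketone, which C-b already holds together once ring D1 exists.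

## Retrosynthesis

**36 from 35.** The nine O–CH3 bonds are cut last. Nonamethyl ether 35 is stable to air, base and chromatography, and BBr3 is the established way to unmask this class; any ionisation at C-a or C-e recloses to the trans rings.

**35 from 28, 32 and 34.** Ring D2 is cut at three bonds: C-d–ring F, C-d–C-e and C-e–O. Carbonate 28 takes up Grignard reagent 32 to give o-quinone methide 33, and the chiral ylide 34 (from salt 31) adds and is displaced by the phenoxide. Ring D2 carries the most acid-labile benzylic ether (2,4-dimethoxyphenyl), so it is made after all Lewis-acidic steps. The forward step must override the remote centres by reagent control.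

**28 from 27 from 26.** The C4–CHO bond is cut. Phenol 26 has a single free hydroxyl, at C3 of ring C, so a magnesium-phenoxide formylation can reach only C2 or C4, and C4 (para to the ring D1 oxygen) is favoured. This is why ring C carries a benzyl ether while every other phenol is a methyl ether.

**26 from 25, 24, 23, 22 and 21.** The C-c–H bond is cut, not simply hydrogenated. Hydrogenation of 21 would add to the convex face and give the C-c epimer. Instead oxygen is placed on the convex face (epoxide 22), and the hydrogen on the neighbouring carbon migrates to C-c across the concave face (ketone 23). The oxygen is then removed through alcohol 24 and acetate 25, together with the benzyl group. This costs three more steps than a hydrogenation, and in return C-c is set by a stereospecific shift and is also under thermodynamic control in 23.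

**21 from 20 (key).** The C-c=CH double bond is cut to a ring C aldehyde and a ring B diaryl ketone. Against a Friedel–Crafts closure at ring B, this cut needs no regiocontrol on a ring with three nucleophilic positions and uses two carbonyl groups that come directly from the building blocks. Keto aldehyde 20 has two stereocentres and one ring fewer than 21.

**20 from 19 from 18.** Only oxidation levels change. Both carbonyl groups are carried as silyl-protected alcohols through the organomagnesium chemistry and are released and oxidised together.

**18 from 11, 15 and 17.** Ring D1 is cut at C-b–ring B, C-b–C-a and C-a–O, by the same three-component annulation as ring D2. The partners are salicylaldehyde carbonate 11, Grignard reagent 15 (from bromide 6) and ylide 17 (from salt 14). The ring B–carbonyl bond is already in 15, so ring B never has to be functionalised in the presence of the equally electron-rich ring C.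

**Building blocks.**
- 11 comes from 3,5-dihydroxybenzyl alcohol 7 through 8, 9 and 10 (silylation, formylation, selective benzylation, carbonate).
- 6 comes from 1 and 3 through 2, 4 and 5.
- 14 and 31 come from benzylic alcohols 12 and 29 and the two enantiomers of isothiocineole, 13 and 30.

## Roads not taken

**Alternative 1: Michael–Claisen annulation that builds ring C and closes ring S.** The cut removes two ring C bonds: C5–C6 (shared with ring S) and C1–C2. In the forward step the β-ketoester carbon of the open-chain ynone A1 adds to the alkyne (7-exo-dig), and the methyl ketone enolate then attacks the ester (6-exo-trig) to give resorcinol A2.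
- Merits: two rings form in one operation. Ring C appears as a free resorcinol whose hydroxyl next to the ketone is chelated, so its two oxygens are easily told apart. C-c is set in an open chain, where catalytic asymmetric aryl addition is routine. On this point the alternative is better than the chosen plan, which needs steps 13 to 16 to place one hydrogen.
- Weak points: the ynone has acidic γ-hydrogens next to C-c and can isomerise to an allenone under the basic conditions. The Michael adduct must have the right alkene geometry for the Claisen closure. A1 itself needs a ring B carrying two different ortho chains. A2 still lacks C-a, C-b and both dihydrofurans, and C-b has to be made from a hindered diaryl ketone.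
- Comparison: the chosen plan sets against the C-c advantage that ring S is closed from two arenes, each available in one to four steps, that no arene is built de novo, and that one annulation serves both dihydrofurans.

**Alternative 2: the three-component o-quinone methide annulation as the central step, used first for ring D2.** The cut is the same as for ring D2 above, but on a simple ring C: O-Boc bromosalicylaldehyde A3, Grignard reagent 32 and ylide 34 would give bromide A4.
- Merits: the reagent-controlled step is run first, on cheap and unhindered material, not second to last against three existing centres. Here the alternative is better than the chosen plan.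
- Weak points: as a key step it solves neither ring S nor C-c. A4 then has to carry the most acid-labile benzylic ether of the molecule through the titanium and boron Lewis acids needed later. Its ring C methoxy group must also be singled out from four others before ring D1 can be made.
- Comparison: the chosen plan uses this same reaction twice as a supporting step. Its order places ring D1 (the more robust 4-methoxyphenyl ether) before the Lewis-acidic middle of the route and ring D2 after it.

**Alternative 3: Danheiser benzannulation that builds ring B last.** The cut removes four carbon–carbon bonds of ring B. Photolysis of diazo ketone A5 would give a vinylketene that combines with ethoxyacetylene A6 to give phenol A7.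
- Merits: neutral conditions, complete regiocontrol of the ring B oxygens, and no hindered aryl–metal chemistry at ring B.
- Weak points: A5 already contains ring S as a cycloheptene with all five stereocentres and both dihydrofurans, so every hard problem has to be solved beforehand without the rigidity that ring B gives. C-c in A5 is γ to the enone carbonyl and would be at risk during diazo transfer. The photolysis has to run in the presence of many electron-rich arenes. The phenol/ethyl ether distinction in A7 is of no use, since all ethers are cleaved at the end.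
- Comparison: the ring B pattern is available directly from 1-bromo-3,5-dimethoxybenzene, so the chosen plan loses nothing by buying it.

Key step: step 12

**Assumptions and remarks**
- Both enantiomers of isothiocineole (4,7,7-trimethyl-6-thiabicyclo[3.2.1]octane) are treated as purchased; each is otherwise one step from the matching limonene enantiomer.
- The (1R,4R,5R)-sulfide is taken to transfer a benzylidene group in the sense that gives (R,R)-epoxides from aldehydes, which corresponds to 2S in a dihydrofuran. Ring D1 (aR) therefore uses the (1S,4S,5S)-sulfide 13 and ring D2 (eS) the (1R,4R,5R)-sulfide 30; the two would change places if the sense proved opposite.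
- Compounds 5, 6, 15, 16, 18 and 19 carry one undefined carbinol centre that is destroyed in step 11. Compounds 24 and 25 carry one that is removed in step 16.

## Route

Step 1
Reactants: 1 1-bromo-3,5-dimethoxybenzene
Product: 2 2-bromo-4,6-dimethoxybenzaldehyde
Conditions: POCl3, DMF, 0 to 80 °C; aq. NaOAc
Reagents that add atoms: N,N-dimethylformamide CN(C)C=O; water O
Why: Vilsmeier–Haack formylation; the position para to one methoxy group and ortho to the other is attacked in preference to the crowded position between the two methoxy groups, and the bromide survives.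

Step 2
Reactants: 2 2-bromo-4,6-dimethoxybenzaldehyde; 3 1-bromo-2,4-dimethoxybenzene
Product: 5 (2-bromo-4,6-dimethoxyphenyl)(2,4-dimethoxyphenyl)methanol (racemic), via Grignard reagent 4 (not isolated)
Conditions: 3, Mg, THF, reflux; then 2, THF, 0 °C to rt; aq. NH4Cl
Reagents that add atoms: none
Why: Grignard addition to an aldehyde; the aryl bromide of 2 does not exchange at 0 °C, and the racemic carbinol centre is of no consequence because it becomes a ketone in step 11.

Step 3
Reactants: 5 (2-bromo-4,6-dimethoxyphenyl)(2,4-dimethoxyphenyl)methanol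
Product: 6 [(2-bromo-4,6-dimethoxyphenyl)(2,4-dimethoxyphenyl)methoxy](tert-butyl)dimethylsilane (racemic)
Conditions: TBSCl, imidazole, DMF, 40 °C
Reagents that add atoms: tert-butyldimethylsilyl chloride CC(C)(C)[Si](C)(C)Cl
Why: Imidazole-catalysed silylation masks the carbinol for the magnesium insertion of step 9; the basic medium avoids ionisation of this very electron-rich benzhydrol.

Step 4
Reactants: 7 3,5-dihydroxybenzyl alcohol
Product: 8 5-{[(tert-butyldiphenylsilyl)oxy]methyl}benzene-1,3-diol
Conditions: TBDPSCl (1.05 equiv), imidazole, DMF, 0 °C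
Reagents that add atoms: tert-butyldiphenylsilyl chloride CC(C)(C)[Si](Cl)(c1ccccc1)c1ccccc1
Why: Chemoselective silylation; under imidazole catalysis the primary alcohol reacts faster than the phenols, and the bulky silyl group is chosen because it should survive the Vilsmeier conditions of step 5.

Step 5
Reactants: 8 5-{[(tert-butyldiphenylsilyl)oxy]methyl}benzene-1,3-diol
Product: 9 2-{[(tert-butyldiphenylsilyl)oxy]methyl}-4,6-dihydroxybenzaldehyde
Conditions: POCl3, DMF, MeCN, 0 °C to rt; H2O, 50 °C
Reagents that add atoms: N,N-dimethylformamide CN(C)C=O; water O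
Why: Vilsmeier–Haack formylation of a 5-substituted resorcinol; attack occurs ortho to one hydroxyl and para to the other (the orcinol pattern), not between the hydroxyls, which places the formyl group next to the silyloxymethyl arm.

Step 6
Reactants: 9 2-{[(tert-butyldiphenylsilyl)oxy]methyl}-4,6-dihydroxybenzaldehyde
Product: 10 4-(benzyloxy)-2-{[(tert-butyldiphenylsilyl)oxy]methyl}-6-hydroxybenzaldehyde
Conditions: BnBr (1.05 equiv), NaHCO3, MeCN, 70 °C
Reagents that add atoms: benzyl bromide BrCc1ccccc1
Why: Williamson etherification; the hydroxyl ortho to the aldehyde is tied up in a hydrogen bond and is the weaker nucleophile, so the para hydroxyl is benzylated selectively with a mild base.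

Step 7
Reactants: 10 4-(benzyloxy)-2-{[(tert-butyldiphenylsilyl)oxy]methyl}-6-hydroxybenzaldehyde
Product: 11 5-(benzyloxy)-3-{[(tert-butyldiphenylsilyl)oxy]methyl}-2-formylphenyl tert-butyl carbonate
Conditions: Boc2O, iPr2NEt, DMAP (cat.), CH2Cl2, rt
Reagents that add atoms: di-tert-butyl dicarbonate CC(C)(C)OC(=O)OC(=O)OC(C)(C)C
Why: DMAP-catalysed O-acylation of the chelated phenol gives the aryl tert-butyl carbonate from which the o-quinone methide is released in step 9.

Step 8
Reactants: 12 4-methoxybenzyl alcohol; 13 (1S,4S,5S)-isothiocineole
Product: 14 (1S,4S,5S)-6-(4-methoxybenzyl)-4,7,7-trimethyl-6-thiabicyclo[3.2.1]octan-6-ium tetrafluoroborate (one diastereomer at sulfur)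
Conditions: HBF4·OEt2, CH2Cl2, 0 °C to rt
Reagents that add atoms: tetrafluoroboric acid [H+].F[B-](F)(F)F
Why: SN1 S-alkylation; the acid ionises the donor-substituted benzylic alcohol and the sulfide captures the cation on its less hindered lone pair, so no unstable benzylic halide is needed.

Step 9
Reactants: 6 [(2-bromo-4,6-dimethoxyphenyl)(2,4-dimethoxyphenyl)methoxy](tert-butyl)dimethylsilane; 11 5-(benzyloxy)-3-{[(tert-butyldiphenylsilyl)oxy]methyl}-2-formylphenyl tert-butyl carbonate; 14 sulfonium tetrafluoroborate
Product: 18 (2R,3R)-6-(benzyloxy)-3-{2-[((tert-butyldimethylsilyl)oxy)(2,4-dimethoxyphenyl)methyl]-3,5-dimethoxyphenyl}-4-{[(tert-butyldiphenylsilyl)oxy]methyl}-2-(4-methoxyphenyl)-2,3-dihydrobenzofuran (both epimers at the silyloxy carbon), via aryl Grignard reagent 15 (not isolated), via o-quinone methide 16 (not isolated), via sulfonium ylide 17 (not isolated)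
Conditions: 6, Mg, LiCl, THF, rt; add to 11, THF, −78 °C; then ylide from 14 and LiN(SiMe3)2 (THF, −78 °C); −78 to 0 °C
Reagents that add atoms: none
Why: o-Quinone methide generation from an O-Boc salicylaldehyde (Grignard addition, Boc transfer to the benzylic alkoxide, loss of tert-butyl carbonate) followed by sulfonium ylide [4+1] annulation (conjugate addition, then 5-exo-tet displacement of the sulfide by the phenoxide with inversion). The ylide of 13 reacts through one conformer and one face, which fixes C-a as R, and the anti arrangement of the two aryl groups in the addition gives the 2,3-trans ring and so C-b as R.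

Step 10
Reactants: 18 bis-silyl ether
Product: 19 {(2R,3R)-6-(benzyloxy)-3-{2-[hydroxy(2,4-dimethoxyphenyl)methyl]-3,5-dimethoxyphenyl}-2-(4-methoxyphenyl)-2,3-dihydrobenzofuran-4-yl}methanol (both carbinol epimers)
Conditions: Bu4NF, THF, 0 °C to rt
Reagents that add atoms: none
Why: Fluoride-mediated desilylation removes both silyl ethers under conditions that leave the acid-sensitive benzhydrol and ring D1 untouched.

Step 11
Reactants: 19 diol
Product: 20 (2R,3R)-6-(benzyloxy)-3-[2-(2,4-dimethoxybenzoyl)-3,5-dimethoxyphenyl]-2-(4-methoxyphenyl)-2,3-dihydrobenzofuran-4-carbaldehyde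
Conditions: Dess–Martin periodinane, NaHCO3, CH2Cl2, rt
Reagents that add atoms: none
Why: Dess–Martin oxidation takes the primary benzylic alcohol to the aldehyde and the diaryl carbinol to the ketone in one operation and merges the two carbinol epimers into one compound. The product is kept from light, since o-alkyl benzaldehydes can photoenolise at the benzylic C-b–H.

Step 12
Reactants: 20 keto aldehyde
Product: 21 (aR,bR)-dibenzosuberene with the C-c=CH double bond in ring S (ring E on C-c as 2,4-dimethoxyphenyl; benzyloxy at C3 of ring C)
Conditions: TiCl4, Zn, pyridine, THF, reflux; slow addition of 20 (final 2 mM)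
Reagents that add atoms: none
Why: McMurry reaction: zinc reduces TiCl4 to low-valent titanium, which transfers one electron to each carbonyl group; the two titanium-bound ketyl carbons couple to a titanium pinacolate, and on heating both C–O bonds are given up to titanium to leave the C-c=CH double bond. The closest known reaction type is the intramolecular McMurry coupling of keto aldehydes to cyclic stilbenes, which includes dibenzo-fused seven-membered rings. Ring S closes by carbon–carbon bond formation between the two tethered ketyl carbons and ends as a seven-membered ring with an endocyclic alkene flanked by rings B and C. No stereocentre is formed; C-a and C-b are spectators, and the pyridine-buffered medium contains neither a strong protic acid nor a base able to remove H-b. The selectivity needed is intramolecular cross-coupling ahead of intermolecular pinacol formation and of simple reduction of the aldehyde. The substrate secures it: the aldehyde sits on the ring C carbon next to the one bearing C-b and the ketone on the ring B carbon next to its point of attachment, so the rigid trans-dihydrofuran holds the two carbonyl carbons within bonding distance, and slow addition at high dilution does the rest. The product is deliberately an alkene, because it is the handle through which oxygen and then hydrogen are brought to C-c in step 13.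

Step 13
Reactants: 21 dibenzosuberene
Product: 23 (aR,bR,cR)-ketone of ring S (C=O on the carbon attached to C5 of ring C; H on C-c), via epoxide 22 (not isolated)
Conditions: DMDO, acetone/CH2Cl2, −20 °C; evaporate; BF3·OEt2 (0.2 equiv), CH2Cl2, −78 °C
Reagents that add atoms: dimethyldioxirane CC1(C)OO1
Why: Epoxidation on the convex face (the face of H-b) followed by Meinwald rearrangement: BF3 opens the epoxide at C-c to the doubly aryl-stabilised cation, and the hydrogen on the neighbouring carbon shifts to C-c across the concave face, anti to the departing oxygen, which sets C-c as R. Hydride shift should be preferred over aryl shift because it needs little twisting of ring S and because the ring C carbon that would migrate is meta to both oxygens. If C-c epimerises through the enol, it should return to the same configuration, which has ring E pseudo-axial and clear of the neighbouring methoxy group of ring B.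

Step 14
Reactants: 23 ketone
Product: 24 (aR,bR,cR)-alcohol of ring S (carbinol centre undefined)
Conditions: NaBH4, CeCl3·7H2O, MeOH/THF, −20 °C
Reagents that add atoms: none
Why: Luche-type borohydride reduction; cerium activation makes carbonyl reduction faster than enolisation so that C-c is not touched, and the configuration of the new carbinol is irrelevant because the oxygen is removed in step 16.

Step 15
Reactants: 24 alcohol
Product: 25 acetate of 24
Conditions: Ac2O, pyridine, DMAP (cat.), CH2Cl2, rt
Reagents that add atoms: acetic anhydride CC(=O)OC(C)=O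
Why: DMAP-catalysed acetylation turns the benzylic hydroxyl into a group that undergoes hydrogenolysis under neutral conditions.

Step 16
Reactants: 25 acetate
Product: 26 (aR,bR,cR)-phenol (ring S saturated with CH2 next to C-c; free hydroxyl at C3 of ring C; all other phenols as methyl ethers)
Conditions: H2 (1–3 bar), 10% Pd/C, EtOAc/EtOH, rt
Reagents that add atoms: none
Why: Catalytic hydrogenolysis cleaves the benzyl aryl ether and the secondary benzylic acetate on the palladium surface without a free cation next to C-c, so no hydride or aryl shift can scramble C-c. Methyl ethers and, under neutral conditions, the cyclic benzylic ether of ring D1 should be retained.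

Step 17
Reactants: 26 phenol
Product: 27 (aR,bR,cR)-salicylaldehyde (26 with CHO at C4 of ring C)
Conditions: MgCl2, Et3N, (CH2O)n, MeCN, reflux
Reagents that add atoms: paraformaldehyde C=O
Why: Casnati–Skattebøl ortho-formylation; the magnesium phenoxide delivers formaldehyde to an ortho carbon only, and of the two the one para to the ring D1 oxygen (C4) is more nucleophilic and less crowded than the one between two oxygens (C2).

Step 18
Reactants: 27 salicylaldehyde
Product: 28 tert-butyl carbonate of 27
Conditions: Boc2O, iPr2NEt, DMAP (cat.), CH2Cl2, rt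
Reagents that add atoms: di-tert-butyl dicarbonate CC(C)(C)OC(=O)OC(=O)OC(C)(C)C
Why: O-acylation of the chelated phenol as in step 7, to arm ring C for the second o-quinone methide release.

Step 19
Reactants: 29 2,4-dimethoxybenzyl alcohol; 30 (1R,4R,5R)-isothiocineole
Product: 31 (1R,4R,5R)-6-(2,4-dimethoxybenzyl)-4,7,7-trimethyl-6-thiabicyclo[3.2.1]octan-6-ium tetrafluoroborate (one diastereomer at sulfur)
Conditions: HBF4·OEt2, CH2Cl2, 0 °C
Reagents that add atoms: tetrafluoroboric acid [H+].F[B-](F)(F)F
Why: SN1 S-alkylation as in step 8; the 2,4-dimethoxybenzyl cation forms even more readily, so the salt is made cold and used at once.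

Step 20
Reactants: 28 tert-butyl carbonate; 1 1-bromo-3,5-dimethoxybenzene; 31 sulfonium tetrafluoroborate
Product: 35 (aR,bR,cR,dS,eS)-nonamethyl ether of the target, via Grignard reagent 32 (not isolated), via o-quinone methide 33 (not isolated), via sulfonium ylide 34 (not isolated)
Conditions: 1, Mg, THF, reflux; add to 28, THF, −78 °C; then ylide from 31 and LiN(SiMe3)2 (THF, −78 °C); −78 to 0 °C
Reagents that add atoms: none
Why: o-Quinone methide generation and sulfonium ylide [4+1] annulation as in step 9. The ylide of 30 fixes C-e as S by reagent control, since the nearest existing centre is four bonds away, and the trans mode of addition then fixes C-d as S.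

Step 21
Reactants: 35 nonamethyl ether
Product: 36 CNP0283541.1 (aR,bR,cR,dS,eS)
Conditions: BBr3 (excess), CH2Cl2, −78 °C to rt; MeOH, then H2O
Reagents that add atoms: none
Why: BBr3 cleavage of the nine aryl methyl ethers; the benzylic carbons C-a and C-e may ionise reversibly under the Lewis acid but should reclose to the trans dihydrofurans, which are the thermodynamic isomers.

## Compound list

1 | 1-bromo-3,5-dimethoxybenzene | COc1cc(Br)cc(OC)c1 | starting material
2 | 2-bromo-4,6-dimethoxybenzaldehyde | COc1cc(Br)c(C=O)c(OC)c1 | intermediate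
3 | 1-bromo-2,4-dimethoxybenzene | COc1ccc(Br)c(OC)c1 | starting material
4 | (2,4-dimethoxyphenyl)magnesium bromide | COc1ccc([Mg]Br)c(OC)c1 | intermediate
5 | (2-bromo-4,6-dimethoxyphenyl)(2,4-dimethoxyphenyl)methanol, racemic | COc1ccc(C(O)c2c(Br)cc(OC)cc2OC)c(OC)c1 | intermediate
6 | [(2-bromo-4,6-dimethoxyphenyl)(2,4-dimethoxyphenyl)methoxy](tert-butyl)dimethylsilane, racemic | COc1ccc(C(O[Si](C)(C)C(C)(C)C)c2c(Br)cc(OC)cc2OC)c(OC)c1 | intermediate
7 | 3,5-dihydroxybenzyl alcohol | OCc1cc(O)cc(O)c1 | starting material
8 | 5-{[(tert-butyldiphenylsilyl)oxy]methyl}benzene-1,3-diol | CC(C)(C)[Si](OCc1cc(O)cc(O)c1)(c1ccccc1)c1ccccc1 | intermediate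
9 | 2-{[(tert-butyldiphenylsilyl)oxy]methyl}-4,6-dihydroxybenzaldehyde | CC(C)(C)[Si](OCc1cc(O)cc(O)c1C=O)(c1ccccc1)c1ccccc1 | intermediate
10 | 4-(benzyloxy)-2-{[(tert-butyldiphenylsilyl)oxy]methyl}-6-hydroxybenzaldehyde | CC(C)(C)[Si](OCc1cc(OCc2ccccc2)cc(O)c1C=O)(c1ccccc1)c1ccccc1 | intermediate
11 | 5-(benzyloxy)-3-{[(tert-butyldiphenylsilyl)oxy]methyl}-2-formylphenyl tert-butyl carbonate | CC(C)(C)[Si](OCc1cc(OCc2ccccc2)cc(OC(=O)OC(C)(C)C)c1C=O)(c1ccccc1)c1ccccc1 | intermediate
12 | 4-methoxybenzyl alcohol | COc1ccc(CO)cc1 | starting material
13 | (1S,4S,5S)-isothiocineole, (1S,4S,5S)-4,7,7-trimethyl-6-thiabicyclo[3.2.1]octane | C[C@H]1CC[C@H]2C[C@@H]1SC2(C)C | starting material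
14 | (1S,4S,5S)-6-(4-methoxybenzyl)-4,7,7-trimethyl-6-thiabicyclo[3.2.1]octan-6-ium tetrafluoroborate, one diastereomer at sulfur (sulfur configuration not written) | C[C@H]1CC[C@H]2C[C@@H]1[S+](Cc1ccc(OC)cc1)C2(C)C.F[B-](F)(F)F | intermediate
15 | {2-[((tert-butyldimethylsilyl)oxy)(2,4-dimethoxyphenyl)methyl]-3,5-dimethoxyphenyl}magnesium bromide, racemic | COc1ccc(C(O[Si](C)(C)C(C)(C)C)c2c([Mg]Br)cc(OC)cc2OC)c(OC)c1 | intermediate
16 | o-quinone methide of ring C: 3-(benzyloxy)-5-(silyloxymethyl)-6-(arylmethylidene)cyclohexa-2,4-dien-1-one, aryl = ring B with its silyloxy(2,4-dimethoxyphenyl)methyl group; alkene geometry undefined | O=C1C=C(OCc2ccccc2)C=C(CO[Si](c2ccccc2)(c2ccccc2)C(C)(C)C)C1=Cc1cc(OC)cc(OC)c1C(O[Si](C)(C)C(C)(C)C)c1ccc(OC)cc1OC | intermediate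
17 | sulfonium 4-methoxybenzylide of 13 | C[C@H]1CC[C@H]2C[C@@H]1[S+]([CH-]c1ccc(OC)cc1)C2(C)C | intermediate
18 | (2R,3R)-6-(benzyloxy)-3-{2-[((tert-butyldimethylsilyl)oxy)(2,4-dimethoxyphenyl)methyl]-3,5-dimethoxyphenyl}-4-{[(tert-butyldiphenylsilyl)oxy]methyl}-2-(4-methoxyphenyl)-2,3-dihydrobenzofuran, both epimers at the silyloxy carbon | COc1ccc([C@@H]2Oc3cc(OCc4ccccc4)cc(CO[Si](c4ccccc4)(c4ccccc4)C(C)(C)C)c3[C@H]2c2cc(OC)cc(OC)c2C(O[Si](C)(C)C(C)(C)C)c2ccc(OC)cc2OC)cc1 | intermediate
19 | {(2R,3R)-6-(benzyloxy)-3-{2-[hydroxy(2,4-dimethoxyphenyl)methyl]-3,5-dimethoxyphenyl}-2-(4-methoxyphenyl)-2,3-dihydrobenzofuran-4-yl}methanol, both carbinol epimers | COc1ccc([C@@H]2Oc3cc(OCc4ccccc4)cc(CO)c3[C@H]2c2cc(OC)cc(OC)c2C(O)c2ccc(OC)cc2OC)cc1 | intermediate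
20 | (2R,3R)-6-(benzyloxy)-3-[2-(2,4-dimethoxybenzoyl)-3,5-dimethoxyphenyl]-2-(4-methoxyphenyl)-2,3-dihydrobenzofuran-4-carbaldehyde | COc1ccc([C@@H]2Oc3cc(OCc4ccccc4)cc(C=O)c3[C@H]2c2cc(OC)cc(OC)c2C(=O)c2ccc(OC)cc2OC)cc1 | intermediate
21 | (aR,bR)-dibenzosuberene: rings A, B, C, D1, S and E assembled, C-c=CH double bond in ring S, benzyloxy at C3 of ring C, six methyl ethers | COc1ccc([C@@H]2Oc3cc(OCc5ccccc5)cc4c3[C@H]2c2cc(OC)cc(OC)c2C(c2ccc(OC)cc2OC)=C4)cc1 | intermediate
22 | (aR,bR)-epoxide of 21, oxirane oxygen on the face of H-b | COc1ccc([C@@H]2Oc3cc(OCc5ccccc5)cc4c3[C@H]2c2cc(OC)cc(OC)c2[C@@]6(c2ccc(OC)cc2OC)O[C@H]64)cc1 | intermediate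
23 | (aR,bR,cR)-ketone: ring S with C=O on the carbon attached to C5 of ring C and H on C-c | COc1ccc([C@@H]2Oc3cc(OCc5ccccc5)cc4c3[C@H]2c2cc(OC)cc(OC)c2[C@@H](c2ccc(OC)cc2OC)C4=O)cc1 | intermediate
24 | (aR,bR,cR)-alcohol from 23, carbinol centre undefined | COc1ccc([C@@H]2Oc3cc(OCc5ccccc5)cc4c3[C@H]2c2cc(OC)cc(OC)c2[C@@H](c2ccc(OC)cc2OC)C4O)cc1 | intermediate
25 | acetate of 24 | COc1ccc([C@@H]2Oc3cc(OCc5ccccc5)cc4c3[C@H]2c2cc(OC)cc(OC)c2[C@@H](c2ccc(OC)cc2OC)C4OC(C)=O)cc1 | intermediate
26 | (aR,bR,cR)-phenol: ring S saturated, free hydroxyl at C3 of ring C, six methyl ethers | COc1ccc([C@@H]2Oc3cc(O)cc4c3[C@H]2c2cc(OC)cc(OC)c2[C@@H](c2ccc(OC)cc2OC)C4)cc1 | intermediate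
27 | (aR,bR,cR)-salicylaldehyde: 26 with CHO at C4 of ring C | COc1ccc([C@@H]2Oc3cc(O)c(C=O)c4c3[C@H]2c2cc(OC)cc(OC)c2[C@@H](c2ccc(OC)cc2OC)C4)cc1 | intermediate
28 | tert-butyl carbonate of 27 | COc1ccc([C@@H]2Oc3cc(OC(=O)OC(C)(C)C)c(C=O)c4c3[C@H]2c2cc(OC)cc(OC)c2[C@@H](c2ccc(OC)cc2OC)C4)cc1 | intermediate
29 | 2,4-dimethoxybenzyl alcohol | COc1ccc(CO)c(OC)c1 | starting material
30 | (1R,4R,5R)-isothiocineole, (1R,4R,5R)-4,7,7-trimethyl-6-thiabicyclo[3.2.1]octane | C[C@@H]1CC[C@@H]2C[C@H]1SC2(C)C | starting material
31 | (1R,4R,5R)-6-(2,4-dimethoxybenzyl)-4,7,7-trimethyl-6-thiabicyclo[3.2.1]octan-6-ium tetrafluoroborate, one diastereomer at sulfur (sulfur configuration not written) | C[C@@H]1CC[C@@H]2C[C@H]1[S+](Cc1ccc(OC)cc1OC)C2(C)C.F[B-](F)(F)F | intermediate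
32 | (3,5-dimethoxyphenyl)magnesium bromide | COc1cc(OC)cc([Mg]Br)c1 | intermediate
33 | o-quinone methide from 28: C3=O and exocyclic C4=CH(3,5-dimethoxyphenyl) on ring C; alkene geometry undefined | COc1ccc([C@@H]2OC3=CC(=O)C(=Cc5cc(OC)cc(OC)c5)C4=C3[C@H]2c2cc(OC)cc(OC)c2[C@@H](c2ccc(OC)cc2OC)C4)cc1 | intermediate
34 | sulfonium 2,4-dimethoxybenzylide of 30 | C[C@@H]1CC[C@@H]2C[C@H]1[S+]([CH-]c1ccc(OC)cc1OC)C2(C)C | intermediate
35 | (aR,bR,cR,dS,eS)-nonamethyl ether of the target | COc1ccc([C@@H]2Oc3cc4c(c5c3[C@H]2c2cc(OC)cc(OC)c2[C@@H](c2ccc(OC)cc2OC)C5)[C@H](c2cc(OC)cc(OC)c2)[C@@H](c2ccc(OC)cc2OC)O4)cc1 | intermediate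
36 | CNP0283541.1, (aR,bR,cR,dS,eS) | Oc1ccc([C@@H]2Oc3cc4c(c5c3[C@H]2c2cc(O)cc(O)c2[C@@H](c2ccc(O)cc2O)C5)[C@H](c2cc(O)cc(O)c2)[C@@H](c2ccc(O)cc2O)O4)cc1 | target

## Step count and risks

Total: 21 steps. Longest linear sequence: 16 steps (7 to 36 through steps 4–7, 9–18, 20 and 21).

**Step 12 (key step).** The most likely failure is intermolecular ketyl coupling, or a stall at the titanium pinacolate, because the diaryl ketone has three ortho substituents and is slow to couple and to deoxygenate. Reductive cleavage of a benzylic C–O bond by low-valent titanium is a lesser concern.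
Fallback: set out from 20 and form the same bond with SmI2 in THF as an intramolecular pinacol coupling, which stops at the ring S 1,2-diol F1. A catalytic amount of TsOH then ionises the tertiary, doubly aryl-stabilised carbinol at C-c and induces pinacol rearrangement by hydride shift. The route is rejoined at ketone 23, whose C-c centre is α to the new carbonyl and therefore under thermodynamic control.

**Step 9.** The most likely failure is incomplete transfer of chirality or poor cis/trans selectivity. The ylide meets an o-quinone methide whose terminus carries an ortho-substituted aryl group and may exist as two alkene isomers, and the ylide may partly decompose before the o-quinone methide is released.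
Fallback: give up reagent control. Set out from 6 and 11 and use the achiral (4-methoxybenzyl)dimethylsulfonium tetrafluoroborate F2 in place of 14. This should give 18 together with its enantiomer F3. Both are taken through steps 10 and 11, the enantiomeric diol F4 leading to the enantiomeric keto aldehyde F5. Preparative chromatography on a chiral stationary phase then separates 20, where the route is rejoined.

**Step 20.** The most likely failure is poor facial selectivity when the chiral ylide has to act against three existing stereocentres on a hindered aldehyde. It is aggravated by reversible ionisation of the very labile 2,4-dimethoxybenzyl sulfonium salt.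
Fallback: replace the annulation by a rhodium-carbene C–H insertion.
- Set out from 27; a Mitsunobu reaction with alcohol 29 (PPh3, diisopropyl azodicarboxylate) gives the aryl 2,4-dimethoxybenzyl ether F6.
- Grignard reagent 32 adds to give carbinol F7, and Dess–Martin oxidation gives diaryl ketone F8.
- Hydrazine under forcing conditions gives hydrazone F9.
- Oxidation with MnO2 to the diazo compound and treatment with Rh2(S-PTAD)4 (dirhodium tetrakis[(S)-(1-adamantyl)(phthalimido)acetate]), or its enantiomer, whichever gives dS, inserts the carbene into the benzylic O–CH2 bond. This gives the 2,3-cis dihydrofuran F10, with C-d set by the catalyst.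
- Catalytic CF3CO2H epimerises C-e through the benzylic cation to the trans ring, and the route is rejoined at 35.

**Step 13.** The most likely failures are migration of the ring C aryl carbon (ring contraction) in place of the hydride shift, or epoxidation on the concave face. Either would misplace or invert C-c.
Fallback: rely on thermodynamic control only. Set out from 21; hydroboration and oxidation (BH3·THF; H2O2, NaOH) add hydrogen and hydroxyl to the convex face to give alcohol F11, which is the C-c epimer. Dess–Martin oxidation gives the epimeric ketone F12. DBU then equilibrates C-c to the more stable configuration with ring E pseudo-axial, and the route is rejoined at 23.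

**Step 16.** The most likely failures are incomplete hydrogenolysis of the hindered secondary benzylic acetate or, on forcing, hydrogenolytic opening of ring D1 at the C-a–O bond.
Fallback: a Barton–McCombie deoxygenation. Set out from 24; NaH, CS2 and MeI give xanthate F13, and Bu3SnH with AIBN in toluene at 90 °C gives benzyl ether F14. A mild hydrogenolysis (H2, Pd/C, EtOAc, rt) then only has to remove the benzyl group, and the route is rejoined at 26.

## Further compounds

F1 | step 12 | (aR,bR)-ring S 1,2-diol from pinacol coupling of 20: tertiary hydroxyl on C-c, secondary hydroxyl on the neighbouring carbon, both new centres undefined | COc1ccc([C@@H]2Oc3cc(OCc5ccccc5)cc4c3[C@H]2c2cc(OC)cc(OC)c2C(O)(c2ccc(OC)cc2OC)C4O)cc1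
F2 | step 9 | (4-methoxybenzyl)dimethylsulfonium tetrafluoroborate | COc1ccc(C[S+](C)C)cc1.F[B-](F)(F)F
F3 | step 9 | (2S,3S)-enantiomer of 18, both epimers at the silyloxy carbon | COc1ccc([C@H]2Oc3cc(OCc4ccccc4)cc(CO[Si](c4ccccc4)(c4ccccc4)C(C)(C)C)c3[C@@H]2c2cc(OC)cc(OC)c2C(O[Si](C)(C)C(C)(C)C)c2ccc(OC)cc2OC)cc1
F4 | step 9 | (2S,3S)-enantiomer of diol 19, both carbinol epimers | COc1ccc([C@H]2Oc3cc(OCc4ccccc4)cc(CO)c3[C@@H]2c2cc(OC)cc(OC)c2C(O)c2ccc(OC)cc2OC)cc1
F5 | step 9 | (2S,3S)-enantiomer of keto aldehyde 20 | COc1ccc([C@H]2Oc3cc(OCc4ccccc4)cc(C=O)c3[C@@H]2c2cc(OC)cc(OC)c2C(=O)c2ccc(OC)cc2OC)cc1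
F6 | step 20 | (aR,bR,cR)-aryl 2,4-dimethoxybenzyl ether of 27 (ether at C3 of ring C, CHO at C4) | COc1ccc([C@@H]2Oc3cc(OCc5ccc(OC)cc5OC)c(C=O)c4c3[C@H]2c2cc(OC)cc(OC)c2[C@@H](c2ccc(OC)cc2OC)C4)cc1
F7 | step 20 | (aR,bR,cR)-carbinol from F6 and 32, carbinol centre undefined | COc1ccc([C@@H]2Oc3cc(OCc5ccc(OC)cc5OC)c(C(O)c5cc(OC)cc(OC)c5)c4c3[C@H]2c2cc(OC)cc(OC)c2[C@@H](c2ccc(OC)cc2OC)C4)cc1
F8 | step 20 | (aR,bR,cR)-diaryl ketone: 3,5-dimethoxybenzoyl group at C4 of ring C | COc1ccc([C@@H]2Oc3cc(OCc5ccc(OC)cc5OC)c(C(=O)c5cc(OC)cc(OC)c5)c4c3[C@H]2c2cc(OC)cc(OC)c2[C@@H](c2ccc(OC)cc2OC)C4)cc1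
F9 | step 20 | hydrazone of F8 | COc1ccc([C@@H]2Oc3cc(OCc5ccc(OC)cc5OC)c(C(=NN)c5cc(OC)cc(OC)c5)c4c3[C@H]2c2cc(OC)cc(OC)c2[C@@H](c2ccc(OC)cc2OC)C4)cc1
F10 | step 20 | (aR,bR,cR,dS,eR)-isomer of 35 with a 2,3-cis ring D2 | COc1ccc([C@@H]2Oc3cc4c(c5c3[C@H]2c2cc(OC)cc(OC)c2[C@@H](c2ccc(OC)cc2OC)C5)[C@H](c2cc(OC)cc(OC)c2)[C@H](c2ccc(OC)cc2OC)O4)cc1
F11 | step 13 | (aR,bR)-alcohol from hydroboration of 21: H on C-c and hydroxyl on the neighbouring carbon both on the face of H-b (C-c epimer of the 24 series) | COc1ccc([C@@H]2Oc3cc(OCc5ccccc5)cc4c3[C@H]2c2cc(OC)cc(OC)c2[C@H](c2ccc(OC)cc2OC)[C@H]4O)cc1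
F12 | step 13 | C-c epimer of ketone 23 | COc1ccc([C@@H]2Oc3cc(OCc5ccccc5)cc4c3[C@H]2c2cc(OC)cc(OC)c2[C@H](c2ccc(OC)cc2OC)C4=O)cc1
F13 | step 16 | S-methyl xanthate of 24 | COc1ccc([C@@H]2Oc3cc(OCc5ccccc5)cc4c3[C@H]2c2cc(OC)cc(OC)c2[C@@H](c2ccc(OC)cc2OC)C4OC(=S)SC)cc1
F14 | step 16 | (aR,bR,cR)-benzyl ether of 26 | COc1ccc([C@@H]2Oc3cc(OCc5ccccc5)cc4c3[C@H]2c2cc(OC)cc(OC)c2[C@@H](c2ccc(OC)cc2OC)C4)cc1
A1 | alternative 1 | methyl 3-{2-[(1R)-1-(2,4-dimethoxyphenyl)-5-oxohex-3-yn-1-yl]-3,5-dimethoxyphenyl}-3-oxopropanoate | COC(=O)CC(=O)c1cc(OC)cc(OC)c1[C@@H](c1ccc(OC)cc1OC)CC#CC(C)=O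
A2 | alternative 1 | (10R)-10-(2,4-dimethoxyphenyl)-2,4-dihydroxy-7,9-dimethoxy-10,11-dihydro-5H-dibenzo[a,d][7]annulen-5-one | Oc1cc(O)c2c(c1)C[C@H](c1ccc(OC)cc1OC)c1c(OC)cc(OC)cc1C2=O
A3 | alternative 2 | 3-bromo-2-formyl-5-methoxyphenyl tert-butyl carbonate | COc1cc(Br)c(C=O)c(OC(=O)OC(C)(C)C)c1
A4 | alternative 2 | (2S,3S)-4-bromo-2-(2,4-dimethoxyphenyl)-3-(3,5-dimethoxyphenyl)-6-methoxy-2,3-dihydrobenzofuran | COc1cc2c(c(Br)c1)[C@H](c1cc(OC)cc(OC)c1)[C@@H](c1ccc(OC)cc1OC)O2
A5 | alternative 3 | cycloheptene diazo ketone: rings A, C, D1, D2, E, F and G of the permethylated target, ring B replaced by a C=C bond of ring S whose carbon next to C-b carries a diazoacetyl group | COc1ccc([C@@H]2Oc3cc4c(c5c3[C@H]2C(C(=O)C=[N+]=[N-])=C[C@@H](c2ccc(OC)cc2OC)C5)[C@H](c2cc(OC)cc(OC)c2)[C@@H](c2ccc(OC)cc2OC)O4)cc1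
A6 | alternative 3 | ethoxyacetylene | CCOC#C
A7 | alternative 3 | target skeleton with ring B as its monoethyl ether phenol and all other phenols methylated | COc1ccc([C@@H]2Oc3cc4c(c5c3[C@H]2c2cc(OCC)cc(O)c2[C@@H](c2ccc(OC)cc2OC)C5)[C@H](c2cc(OC)cc(OC)c2)[C@@H](c2ccc(OC)cc2OC)O4)cc1
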